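All runs were generated by integration for an exercise; scatter was added.

Late in the dusk run the starting material stands still, 8.9 % at 12.0 h and 9.1 % at 25.0 h, while target sinks from 50.6 % to 24.4 %. So we read time in two parts: a fork, then a clock.

all flasks: starting material 0.051 M
- autumn: coupling partner 0.051 M; second substrate 0.255 M; run made earlier
- dusk: coupling partner 0.11 M; second substrate 0.255 M; run made earlier
- spring: coupling partner 0.0765 M; second substrate 0.51 M; run made earlier
- flask: coupling partner 0.0765 M; second substrate 0.255 M; time 40 h

| run | time / h | over-reaction product / % | starting material / % | target / % |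
|---|---|---|---|---|
| autumn | 3.00 | 5.7 | 48.7 | 46.3 |
| autumn | 8.00 | 17.1 | 45.4 | 37.5 |
| autumn | 15.0 | 29.7 | 44.9 | 25.4 |
| autumn | 25.0 | 40.1 | 44.7 | 14.5 |
| dusk | 6.00 | 21.5 | 11.4 | 68.2 |
| dusk | 12.0 | 41.2 | 8.9 | 50.6 |
| dusk | 20.0 | 59.0 | 9.5 | 32.6 |
| dusk | 25.0 | 66.9 | 9.1 | 24.4 |
| spring | 6.00 | 14.1 | 43.3 | 42.5 |
| spring | 12.0 | 26.1 | 43.1 | 30.3 |
| spring | 20.0 | 37.6 | 43.4 | 19.3 |
| spring | 25.0 | 41.2 | 43.3 | 15.8 |

(scatter of a reading: 0.5 percentage points)

- the species that holds most of what was charged as starting material, at 40 h (target / over-reaction product / starting material)
- the largest share itself, whichever of these holds it, in percent of the starting material charged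

- the numbers in the tables scatter with a standard deviation of 0.5 percentage points

1. Follow one molecule of coupling partner, which we take as the limiting reagent. It meets starting material or second substrate, with odds s times the ratio of their amounts. Let f be the fraction of starting material left, w the partner wasted as a fraction of the starting material charged, and r the charge of starting material over that of second substrate, counted as constant. Summing the odds gives −ln f = s·r·w.

2. Late readings give s as 9.01 (autumn), 9.60 (dusk) and 8.97 (spring). We carry their mean, the selectivity factor 9.19.

3. In the flask, s·r is 1.84. Trying f = 0.250 returns 0.252, so we keep that.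

4. Target in the dusk run falls at 0.0541 h⁻¹. Starting this clock at zero, the flask holds target 0.0859 at 40 h and over-reaction product 0.662, more than starting material.

5. The weak link is that one-run clock. The autumn run gives 0.0559 h⁻¹ and the spring run 0.0521 h⁻¹, which put over-reaction product at 0.668 and 0.655.

The forecast names over-reaction product at 66 %, holding that “Part of it is lost to a side reaction with the second substrate.”

The flask gives over-reaction product at 66.2 %, with starting material 25.0 % and target 8.78 %.

    target → over-reaction product (k = 9.20 × 10⁻⁴ min⁻¹)
    starting material + coupling partner → target (k = 0.230 M⁻¹ min⁻¹)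
    second substrate + coupling partner → second product (k = 0.0270 M⁻¹ min⁻¹)

At 0.964 h the flask's coupling partner has a half-life of 1.8 h by the wasting path, against 13 h for target. Reckoned with s, the odds for starting material sink from 1.84 at the start to 0.464 at the remainder; at 0.964 h, well before that remainder, the flask's partner already goes to second substrate 1.1 times as fast as to starting material. For a neighbouring flask with 1.0 M of second substrate, s·r is 0.469, and trying 0.600 returns f = 0.597, more than the converted rest. Computed, it holds 60.9 % starting material against 34.7 % over-reaction product. The forecast's species would fail from 0.583 M of second substrate, where the two stand equal.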